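**Retrosynthetic overview**
- The primary amide 12 comes from arylacetic acid 10 by activation and ammonolysis.
- Acid 10 comes from arylpyruvic acid 9 by oxidative decarboxylation (loss of the carboxyl carbon), and 9 from hydrolysis of azlactone 7.
- Key C–C bond (the future CH2–C(=O) bond): Erlenmeyer–Plöchl aldol-type condensation of 3,5-diiodo-4-methoxybenzaldehyde 4 with N-acetylglycine 5.
- Aldehyde 4 comes from 4-hydroxybenzaldehyde 1 by ortho,ortho-diiodination and O-methylation.
- Rings: the benzene ring is purchased; the only ring formed is the transient oxazolone (step 3), which is opened again in step 4.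

Assumption: the target has no stereocentre and no stereogenic double bond, so "single enantiomer" is taken to mean the one achiral compound drawn.

**Route**

Step 1
Reactants: 1 4-hydroxybenzaldehyde
Product: 3 4-hydroxy-3,5-diiodobenzaldehyde, via 4-hydroxy-3-iodobenzaldehyde 2 (not isolated)
Conditions: ICl (2.2 equiv), AcOH, rt then 60 °C; pour into water, aq Na2S2O3 wash, filter
Reagents that add atoms: iodine monochloride, ClI
Why: Twofold electrophilic aromatic substitution (iodination) at the two positions ortho to the strongly activating OH, the para position being blocked by CHO, so it stops at the 3,5-diiodide; no stereocentre is formed.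

Step 2
Reactants: 3 4-hydroxy-3,5-diiodobenzaldehyde
Product: 4 3,5-diiodo-4-methoxybenzaldehyde
Conditions: MeI (1.5 equiv), K2CO3 (2 equiv), DMF, rt to 40 °C
Reagents that add atoms: iodomethane, CI
Why: Williamson ether synthesis (SN2 on MeI); the phenol is acidified by the two ortho iodines and the para formyl group, so K2CO3 deprotonates it fully, and the small electrophile tolerates the flanking iodines.

Step 3
Reactants: 4 3,5-diiodo-4-methoxybenzaldehyde; 5 N-acetylglycine
Product: 7 (Z)-4-(3,5-diiodo-4-methoxybenzylidene)-2-methyloxazol-5(4H)-one, via 2-methyloxazol-5(4H)-one 6 (not isolated)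
Conditions: Ac2O (3 equiv), NaOAc (1 equiv), 100–110 °C, 2 h; cool, cold EtOH/H2O, filter
Reagents that add atoms: none
Why: Erlenmeyer–Plöchl azlactone synthesis: Ac2O cyclodehydrates 5 to oxazolone 6, whose acidic C4–H2 undergoes an aldol-type (Perkin) condensation with the non-enolisable aldehyde and dehydrates to the thermodynamically favoured Z-alkene; no stereocentre is formed.

Step 4
Reactants: 7 (Z)-4-(3,5-diiodo-4-methoxybenzylidene)-2-methyloxazol-5(4H)-one
Product: 9 3-(3,5-diiodo-4-methoxyphenyl)-2-oxopropanoic acid, via (Z)-2-acetamido-3-(3,5-diiodo-4-methoxyphenyl)acrylic acid 8 (not isolated)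
Conditions: 3 M aq HCl/AcOH (1:1), reflux, 4–6 h; cool, filter (7 + 3 H2O + HCl → 9 + AcOH + NH4Cl)
Reagents that add atoms: water, O
Why: Acid-catalysed hydrolysis opens the azlactone to the acetamidoacrylic acid and then cleaves the enamide via its protonated imine tautomer to the α-keto acid (isolated largely as the enol); aryl iodides and the aryl methyl ether are inert to hot dilute HCl.

Step 5
Reactants: 9 3-(3,5-diiodo-4-methoxyphenyl)-2-oxopropanoic acid
Product: 10 2-(3,5-diiodo-4-methoxyphenyl)acetic acid
Conditions: 30% aq H2O2 (1.5 equiv), 10% aq NaOH, 0 °C → rt, 12 h; then HCl to pH 1, filter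
Reagents that add atoms: hydrogen peroxide, OO
Why: Oxidative decarboxylation of an α-keto acid: hydroperoxide anion adds to the ketone and the adduct fragments with loss of CO2 to the one-carbon-shorter carboxylate; nothing else in the molecule is oxidised by cold alkaline peroxide.

Step 6
Reactants: 10 2-(3,5-diiodo-4-methoxyphenyl)acetic acid
Product: 12 2-(3,5-diiodo-4-methoxyphenyl)acetamide, via 2-(3,5-diiodo-4-methoxyphenyl)-1-(imidazol-1-yl)ethanone 11 (not isolated)
Conditions: CDI (1.2 equiv), THF, rt, 1 h; then 28% aq NH3 (excess), 0 °C → rt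
Reagents that add atoms: ammonia, N
Why: CDI activation to the acylimidazole followed by nucleophilic acyl substitution with ammonia gives the primary amide under mild, neutral-to-basic conditions that leave the Ar–I bonds and the methyl ether untouched.

**Compound list**
1 | 4-hydroxybenzaldehyde | O=Cc1ccc(O)cc1 | starting material
2 | 4-hydroxy-3-iodobenzaldehyde | O=Cc1ccc(O)c(I)c1 | intermediate (not isolated)
3 | 4-hydroxy-3,5-diiodobenzaldehyde | O=Cc1cc(I)c(O)c(I)c1 | intermediate
4 | 3,5-diiodo-4-methoxybenzaldehyde | COc1c(I)cc(C=O)cc1I | intermediate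
5 | N-acetylglycine | CC(=O)NCC(=O)O | starting material
6 | 2-methyloxazol-5(4H)-one | CC1=NCC(=O)O1 | intermediate (not isolated)
7 | (Z)-4-(3,5-diiodo-4-methoxybenzylidene)-2-methyloxazol-5(4H)-one | CC1=N/C(=C\c2cc(I)c(OC)c(I)c2)C(=O)O1 | intermediate
8 | (Z)-2-acetamido-3-(3,5-diiodo-4-methoxyphenyl)acrylic acid | CC(=O)N/C(=C\c1cc(I)c(OC)c(I)c1)C(=O)O | intermediate (not isolated)
9 | 3-(3,5-diiodo-4-methoxyphenyl)-2-oxopropanoic acid | COc1c(I)cc(CC(=O)C(=O)O)cc1I | intermediate
10 | 2-(3,5-diiodo-4-methoxyphenyl)acetic acid | COc1c(I)cc(CC(=O)O)cc1I | intermediate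
11 | 2-(3,5-diiodo-4-methoxyphenyl)-1-(imidazol-1-yl)ethanone | COc1c(I)cc(CC(=O)n2ccnc2)cc1I | intermediate (not isolated)
12 | 2-(3,5-diiodo-4-methoxyphenyl)acetamide | COc1c(I)cc(CC(N)=O)cc1I | target

**Summary**
Total step count: 6. Longest linear sequence: 6 steps (1 → 12).

**Steps most likely to fail, with fallbacks**

Step 3 (Erlenmeyer condensation; N-acetylglycine azlactones can form in modest yield with tarring). Fallback sets out from 4 and comes back at 10. Aldehyde 4 is condensed in a Knoevenagel-type reaction with methyl (methylthio)methyl sulfoxide (Triton B, THF, reflux) to give the ketene dithioacetal S-oxide 1,3-diiodo-2-methoxy-5-[2-(methylsulfinyl)-2-(methylthio)ethenyl]benzene F1 (E/Z mixture, racemic at sulfur, used as such). Treatment of this with HCl in EtOH at rt gives ethyl 2-(3,5-diiodo-4-methoxyphenyl)acetate F2. Saponification (LiOH, THF/H2O, then HCl) delivers acid 10, bypassing the azlactone and the keto acid altogether.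

Step 4 (acid hydrolysis of the poorly soluble azlactone; the arylpyruvic acid can degrade on prolonged heating). Fallback sets out from 4 and comes back at 9. Aldehyde 4 is condensed with hydantoin (ethanolamine, EtOH/H2O, 90 °C) to give (Z)-5-(3,5-diiodo-4-methoxybenzylidene)imidazolidine-2,4-dione F3. This is cleaved in refluxing 20% aq NaOH (ammonia evolved) and acidified cold to give keto acid 9, so the keto acid is released under basic rather than acidic conditions from a different heterocycle.

Step 5 (oxidative decarboxylation; arylpyruvic acids can self-condense or cleave to the aldehyde in base before the peroxide acts). Fallback sets out from 9 and comes back at 12. Keto acid 9 is converted with NH2OH·HCl/NaOAc in aq EtOH to (E)-2-(hydroxyimino)-3-(3,5-diiodo-4-methoxyphenyl)propanoic acid F4. Warming F4 in Ac2O causes decarboxylative dehydration to 2-(3,5-diiodo-4-methoxyphenyl)acetonitrile F5. Radziszewski hydration (30% H2O2, K2CO3, DMSO, rt) gives amide 12 directly, so step 6 is skipped as well.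

**Further compounds**
F1 | step 3 | 1,3-diiodo-2-methoxy-5-[2-(methylsulfinyl)-2-(methylthio)ethenyl]benzene (E/Z mixture, racemic sulfoxide) | COc1c(I)cc(C=C(SC)S(C)=O)cc1I
F2 | step 3 | ethyl 2-(3,5-diiodo-4-methoxyphenyl)acetate | CCOC(=O)Cc1cc(I)c(OC)c(I)c1
F3 | step 4 | (Z)-5-(3,5-diiodo-4-methoxybenzylidene)imidazolidine-2,4-dione | O=C1N/C(=C\c2cc(I)c(OC)c(I)c2)C(=O)N1
F4 | step 5 | (E)-2-(hydroxyimino)-3-(3,5-diiodo-4-methoxyphenyl)propanoic acid | COc1c(I)cc(C/C(=N\O)C(=O)O)cc1I
F5 | step 5 | 2-(3,5-diiodo-4-methoxyphenyl)acetonitrile | COc1c(I)cc(CC#N)cc1I
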